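**Plan**

- The C40 chain is cut at C11=C12 and C11′=C12′ (two Horner–Wadsworth–Emmons olefinations on a C10 bisphosphonate), giving two C15 aldehydes. Both are cut at C6–C7 back to one ring ketone plus an enynol acetylide; the dihydrofuran half is also cut at O–C8′ (closure onto an allene).
- The ring ketone is cut at C3–C4 and C5–C6: C4, C5 and the C5 methyl are acetone; C3 and C6 are the two aldehyde carbons of 2,2-dimethylbutanedial.
- Enabling feature: in ring C1–C6 the pair C3–OH/C5–OH is a 1,3-diol (aldol retron of the acetone carbonyl C5) and C5(OH)–C6(O) is an acyloin (benzoin retron) once C6 is a ketone. The quaternary carbon C1 makes the two aldehydes unlike, one unhindered and one neopentyl.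
- Forward order: cyclohexane ring first (aldol–benzoin), then the C7–C11 chain at C6 for both halves, then the dihydrofuran ring of the second half from an allene, then C15 + C10 + C15 and desilylation.
- Stereochemistry: C3 from (S)-proline; C5 relayed from C3 in the ring closure; C6 from axial acetylide attack anti to the axial C5 silyloxy group; C8′ from the allene axis, itself set by anti SN2′ hydride delivery relative to C6–O. E double bonds come from trans-hydroalumination and the olefinations.

Key step: step 2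

Remark: carotenoid numbering is used throughout (ring C1–C6, chain C7–C15, primed numbers for the dihydrofuran half); compounds 1, 4, 8 and 21 are taken as purchasable.

**Route**

Step 1
Reactants: 1 2,2-dimethylpent-4-enal
Product: 3 2,2-dimethylbutanedial, via ozonide 2 (not isolated)
Conditions: O3, CH2Cl2, −78 °C; then PPh3, −78 °C to rt; used as a solution
Reagents that add atoms: ozone, O=[O+][O-]
Why: Ozonolysis with reductive work-up cuts only the terminal alkene and leaves the hindered aldehyde untouched, so the 1,4-dialdehyde carrying C3 and C6 at the aldehyde level should result without any stereochemical issue.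

Step 2
Reactants: 3 2,2-dimethylbutanedial; 4 acetone
Product: 6 (2R,4S)-2,4-dihydroxy-2,6,6-trimethylcyclohexan-1-one, via aldol 5 (not isolated)
Conditions: (S)-proline (20 mol%), acetone–DMSO 1:4, 4 °C; then 2-(pentafluorophenyl)-6,7-dihydro-5H-pyrrolo[2,1-c][1,2,4]triazol-2-ium tetrafluoroborate (10 mol%), NaOAc (20 mol%), same flask, 40 °C
Reagents that add atoms: none
Why: Proposed new method: the enamine from (S)-proline and acetone adds to the re face of the unhindered C3 aldehyde of 3 through the usual carboxylic-acid-bound chair (bond C3–C4, aldol 5, resting largely as its five-ring lactol), and the triazolylidene then adds to the neopentyl C6 aldehyde to give an acyl-anion equivalent that attacks the C5 methyl ketone and, after loss of the carbene, leaves acyloin 6 (bond C5–C6). The closest known reaction types are the proline-catalysed aldol of acetone with aldehydes, the carbene-catalysed intramolecular aldehyde–ketone benzoin, and amine/carbene relay cascades in which a conjugate addition precedes the benzoin; an aldol–benzoin [4+2] assembly of a cyclohexane from a 1,4-dialdehyde and a ketone has not been shown. The six-membered ring closes by a 6-exo-trig carbonyl addition. C3 (S) is set by the amine catalyst, and C5 (R) by the C3 centre, because in the chair-like closure with the C3 hydroxyl equatorial the ketone methyl must also be equatorial to avoid a syn-axial clash with the axial C1 methyl, which puts the C5 oxygen axial and trans to the C3 hydroxyl. The step needs the two aldehydes of 3 to take different roles (acceptor at C3, acyl donor at C6) and the aldol to stop after one acetone; the quaternary carbon C1 secures both, since the aldehyde next to it cannot enolise, is shielded from the enamine, and is masked as the lactol of the new C3 hydroxyl once the first bond is made, from which only the small carbene draws it back.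

Step 3
Reactants: 6 (2R,4S)-2,4-dihydroxy-2,6,6-trimethylcyclohexan-1-one
Product: 7 (2R,4S)-2,6,6-trimethyl-2,4-bis(triethylsilyloxy)cyclohexan-1-one
Conditions: Et3SiOTf (2.5 equiv), 2,6-lutidine, CH2Cl2, −78 to 0 °C
Reagents that add atoms: triethylsilyl trifluoromethanesulfonate, CC[Si](CC)(CC)OS(=O)(=O)C(F)(F)F
Why: Silyl ether formation with a silyl triflate and a hindered pyridine base should cap the secondary and the tertiary ketol hydroxyl alike, removing acidic protons before the organolithium steps and placing a bulky axial group at C5.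

Step 4
Reactants: 7 (2R,4S)-2,6,6-trimethyl-2,4-bis(triethylsilyloxy)cyclohexan-1-one; 8 (2E)-3-methylpent-2-en-4-yn-1-ol
Product: 10 (1R,2R,4S)-1-[(3E)-5-hydroxy-3-methylpent-3-en-1-yn-1-yl]-2,6,6-trimethyl-2,4-bis(triethylsilyloxy)cyclohexan-1-ol, via dilithio enynolate 9 (not isolated)
Conditions: 8 (2.2 equiv), n-BuLi (4.3 equiv), THF, −78 to −20 °C; then 7, −78 to −30 °C; sat. aq. NH4Cl at −78 °C
Reagents that add atoms: none
Why: 1,2-Addition of the lithium acetylide to the ketone should occur axially, from the ring face opposite to the axial C5 silyloxy group and the axial C1 methyl in the chair that keeps the C3 silyloxy group equatorial, which places the new C6 hydroxyl cis to the C5 oxygen and the alkynyl group trans to it, as the target requires.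

Step 5
Reactants: 10 acetylenic diol
Product: 11 (1S,2R,4S)-1-[(1E,3E)-5-hydroxy-3-methylpenta-1,3-dien-1-yl]-2,6,6-trimethyl-2,4-bis(triethylsilyloxy)cyclohexan-1-ol
Conditions: NaAlH2(OCH2CH2OCH3)2 (4 equiv), THF, 0 °C to rt; aq. potassium sodium tartrate (KNaC4H4O6)
Reagents that add atoms: none
Why: Alkoxide-directed trans-hydroalumination of the tertiary propargylic alcohol, followed by protonolysis of the vinylalane, should give only the (7E)-alkene and leave the C9=C10 double bond and the silyl ethers alone (propargylic alcohol reduction).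

Step 6
Reactants: 11 dienediol
Product: 12 (2E,4E)-5-[(1S,2R,4S)-1-hydroxy-2,6,6-trimethyl-2,4-bis(triethylsilyloxy)cyclohexyl]-3-methylpenta-2,4-dienal
Conditions: MnO2 (activated, excess), CH2Cl2, rt
Reagents that add atoms: none
Why: Activated MnO2 oxidises only the primary allylic alcohol at C11 to the dienal, since the tertiary allylic C6 hydroxyl cannot be oxidised and the silyl ethers are inert (allylic alcohol oxidation).

Step 7
Reactants: 8 (2E)-3-methylpent-2-en-4-yn-1-ol
Product: 13 tert-butyldimethyl{[(2E)-3-methylpent-2-en-4-yn-1-yl]oxy}silane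
Conditions: t-BuMe2SiCl, imidazole, DMF, 0 °C to rt
Reagents that add atoms: tert-butyldimethylsilyl chloride, CC(C)(C)[Si](C)(C)Cl
Why: Standard silylation of the primary alcohol keeps the C11 oxygen inert toward the chloroformate and the palladium catalyst of the next two steps (silyl ether formation).

Step 8
Reactants: 7 (2R,4S)-2,6,6-trimethyl-2,4-bis(triethylsilyloxy)cyclohexan-1-one; 13 silyl-protected enyne
Product: 16 (1R,2R,4S)-1-[(3E)-5-(tert-butyldimethylsilyloxy)-3-methylpent-3-en-1-yn-1-yl]-2,6,6-trimethyl-2,4-bis(triethylsilyloxy)cyclohexyl methyl carbonate, via lithium acetylide 14 (not isolated), via lithium alkoxide 15 (not isolated)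
Conditions: 13 (1.5 equiv), n-BuLi (1.45 equiv), THF, −78 °C; then 7, −78 to −40 °C; then ClCO2CH3 (3 equiv), −78 to 0 °C
Reagents that add atoms: methyl chloroformate, COC(=O)Cl
Why: The same axial acetylide addition as in step 4 sets C6, and the tertiary propargylic lithium alkoxide is acylated in the flask to the carbonate, which becomes the leaving group on the ring face of the C5 oxygen (ketone alkynylation followed by O-acylation).

Step 9
Reactants: 16 propargylic carbonate
Product: 17 vinylallene tert-butyl{[(2E)-3-methyl-5-[(2R,4S)-2,6,6-trimethyl-2,4-bis(triethylsilyloxy)cyclohexylidene]penta-2,4-dien-1-yl]oxy}dimethylsilane with S allene axis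
Conditions: Pd2(dba)3·CHCl3 (2.5 mol%), PBu3 (10 mol%), HCO2NH4 (3 equiv), THF, rt
Reagents that add atoms: none
Why: Zerovalent palladium should displace the propargylic carbonate in an SN2′ sense from the side of C8 opposite to the leaving group, and hydride from formate is then passed from palladium to C8 with retention, so hydrogen enters anti to the C6–O bond and the allene forms with the C9 substituent on the ring face that carries the C5 oxygen (formate hydrogenolysis of a propargylic carbonate, centre-to-axis chirality transfer).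

Step 10
Reactants: 17 vinylallene
Product: 18 (1S,3R)-4-[(3E)-5-hydroxy-3-methylpenta-1,3-dien-1-ylidene]-3,5,5-trimethylcyclohexane-1,3-diol with S allene axis
Conditions: Bu4NF (4 equiv), THF, 0 °C to rt
Reagents that add atoms: none
Why: Fluoride cleaves the three silyl ethers and frees the tertiary C5 hydroxyl next to the allene, an arrangement that is stable in the natural allenic carotenoid end groups (desilylation).

Step 11
Reactants: 18 allenic triol
Product: 19 (2R,6S,7aR)-2-[(2E)-4-hydroxybut-2-en-2-yl]-4,4,7a-trimethyl-2,4,5,6,7,7a-hexahydro-1-benzofuran-6-ol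
Conditions: (Ph3P)AuNTf2 (2 mol%), THF, −20 to 0 °C
Reagents that add atoms: none
Why: Monovalent gold activates the C7=C8 π bond of the α-hydroxyallene and the tertiary C5 hydroxyl, the only one that can reach, adds to C8 in the plane of the ring, which closes the 2,5-dihydrofuran and carries the axial chirality into the (8R) centre of the target (5-endo cycloisomerisation of an α-hydroxyallene with axis-to-centre chirality transfer).

Step 12
Reactants: 19 dihydrofuran diol
Product: 20 (2E)-3-[(2R,6S,7aR)-6-hydroxy-4,4,7a-trimethyl-2,4,5,6,7,7a-hexahydro-1-benzofuran-2-yl]but-2-enal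
Conditions: MnO2 (activated, excess), CH2Cl2, rt
Reagents that add atoms: none
Why: MnO2 oxidises the primary allylic alcohol to the enal and leaves the secondary non-allylic C3′ hydroxyl alone, while the quaternary C5′ rules out aromatisation of the dihydrofuran (allylic alcohol oxidation).

Step 13
Reactants: 21 (2E,4E,6E)-2,7-dimethylocta-2,4,6-trienedial
Product: 22 (2E,4E,6E)-2,7-dimethylocta-2,4,6-triene-1,8-diol
Conditions: NaBH4, MeOH–THF, 0 °C
Reagents that add atoms: none
Why: Borohydride 1,2-reduction of both enal carbonyls should give the bis-allylic diol with the three E double bonds unchanged (carbonyl reduction).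

Step 14
Reactants: 22 (2E,4E,6E)-2,7-dimethylocta-2,4,6-triene-1,8-diol
Product: 23 (2E,4E,6E)-1,8-dibromo-2,7-dimethylocta-2,4,6-triene
Conditions: PBr3 (0.7 equiv), pyridine (cat.), Et2O, −10 °C; used at once
Reagents that add atoms: phosphorus tribromide, BrP(Br)Br
Why: SN2 bromination of the primary allylic alcohols at low temperature should give the dibromide without allylic transposition (alcohol to bromide conversion).

Step 15
Reactants: 23 (2E,4E,6E)-1,8-dibromo-2,7-dimethylocta-2,4,6-triene
Product: 24 tetraethyl [(2E,4E,6E)-2,7-dimethylocta-2,4,6-triene-1,8-diyl]bis(phosphonate)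
Conditions: P(OEt)3 (excess), 90 °C
Reagents that add atoms: triethyl phosphite, CCOP(OCC)OCC
Why: The Michaelis–Arbuzov reaction of the primary allylic bromides with triethyl phosphite gives the bisphosphonate and expels bromoethane.

Step 16
Reactants: 24 C10 bisphosphonate; 20 dihydrofuran enal
Product: 26 diethyl [(2E,4E,6E,8E,10E)-11-[(2R,6S,7aR)-6-hydroxy-4,4,7a-trimethyl-2,4,5,6,7,7a-hexahydro-1-benzofuran-2-yl]-2,7-dimethyldodeca-2,4,6,8,10-pentaen-1-yl]phosphonate, via sodium phosphonate 25 (not isolated)
Conditions: 24 (3 equiv), NaN(SiMe3)2 (2 equiv), THF, −78 °C; then 20, −78 to 0 °C; dark, argon; excess 24 recovered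
Reagents that add atoms: none
Why: Horner–Wadsworth–Emmons olefination of the allylic phosphonate anion with the enal should form the (11′E) double bond; the excess of bisphosphonate limits reaction to one end (one equivalent of anion is spent on the free hydroxyl), and adding the aldehyde to a preformed anion at low temperature avoids deprotonation at the doubly allylic C8′–H.

Step 17
Reactants: 26 C25 phosphonate; 12 bis(triethylsilyl) C15 dienal
Product: 28 (3S,5R,6S,3′S,5′R,8′R)-5′,8′-epoxy-3,5-bis(triethylsilyloxy)-5,6,5′,8′-tetrahydro-β,β-carotene-6,3′-diol, via disodium salt 27 (not isolated)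
Conditions: NaN(SiMe3)2 (2.05 equiv), THF, −78 °C; then 12 (1.2 equiv), −78 to 0 °C; dark, argon
Reagents that add atoms: none
Why: A second Horner–Wadsworth–Emmons olefination, now of the pentaenyl-stabilised phosphonate anion with dienal 12, should form the (11E) double bond and complete the all-E C40 chain, the free hydroxyls being carried as alkoxides or left protonated by the weakly basic carbanion.

Step 18
Reactants: 28 bis(triethylsilyl) ether of the target
Product: 29 (3S,5R,6S,3′S,5′R,8′R)-5′,8′-epoxy-5,6,5′,8′-tetrahydro-β,β-carotene-3,5,6,3′-tetrol (the target, all-E)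
Conditions: Bu4NF (3 equiv), THF, 0 °C to rt, dark
Reagents that add atoms: none
Why: Fluoride removes the two triethylsilyl groups without acid, so that neither the tertiary allylic C6 hydroxyl nor the doubly allylic C8′ ether is ionised and no stereocentre is touched (desilylation).

**Compound list**

1 | 2,2-dimethylpent-4-enal | C=CCC(C)(C)C=O | starting material
2 | 2,2-dimethyl-3-(1,2,4-trioxolan-3-yl)propanal (ozonide, ring carbon not controlled) | O=CC(C)(C)CC1OCOO1 | intermediate
3 | 2,2-dimethylbutanedial | O=CCC(C)(C)C=O | intermediate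
4 | acetone | CC(C)=O | starting material
5 | (4S)-4-hydroxy-2,2-dimethyl-6-oxoheptanal (in equilibrium with its five-ring lactol) | O=CC(C)(C)C[C@H](O)CC(C)=O | intermediate
6 | (2R,4S)-2,4-dihydroxy-2,6,6-trimethylcyclohexan-1-one | O=C1C(C)(C)C[C@H](O)C[C@@]1(C)O | intermediate
7 | (2R,4S)-2,6,6-trimethyl-2,4-bis(triethylsilyloxy)cyclohexan-1-one | O=C1C(C)(C)C[C@H](O[Si](CC)(CC)CC)C[C@@]1(C)O[Si](CC)(CC)CC | intermediate
8 | (2E)-3-methylpent-2-en-4-yn-1-ol | C#C/C(C)=C/CO | starting material
9 | dilithium salt of 8 (lithium acetylide and lithium alkoxide) | [Li]C#C/C(C)=C/CO[Li] | intermediate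
10 | (1R,2R,4S)-1-[(3E)-5-hydroxy-3-methylpent-3-en-1-yn-1-yl]-2,6,6-trimethyl-2,4-bis(triethylsilyloxy)cyclohexan-1-ol (1-OH cis to the 2-silyloxy group) | OC/C=C(C)/C#C[C@]1(O)C(C)(C)C[C@H](O[Si](CC)(CC)CC)C[C@@]1(C)O[Si](CC)(CC)CC | intermediate
11 | (1S,2R,4S)-1-[(1E,3E)-5-hydroxy-3-methylpenta-1,3-dien-1-yl]-2,6,6-trimethyl-2,4-bis(triethylsilyloxy)cyclohexan-1-ol | OC/C=C(C)/C=C/[C@]1(O)C(C)(C)C[C@H](O[Si](CC)(CC)CC)C[C@@]1(C)O[Si](CC)(CC)CC | intermediate
12 | (2E,4E)-5-[(1S,2R,4S)-1-hydroxy-2,6,6-trimethyl-2,4-bis(triethylsilyloxy)cyclohexyl]-3-methylpenta-2,4-dienal | O=C/C=C(C)/C=C/[C@]1(O)C(C)(C)C[C@H](O[Si](CC)(CC)CC)C[C@@]1(C)O[Si](CC)(CC)CC | intermediate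
13 | tert-butyldimethyl{[(2E)-3-methylpent-2-en-4-yn-1-yl]oxy}silane | C#C/C(C)=C/CO[Si](C)(C)C(C)(C)C | intermediate
14 | lithium acetylide of 13 | [Li]C#C/C(C)=C/CO[Si](C)(C)C(C)(C)C | intermediate
15 | lithium (1R,2R,4S)-1-[(3E)-5-(tert-butyldimethylsilyloxy)-3-methylpent-3-en-1-yn-1-yl]-2,6,6-trimethyl-2,4-bis(triethylsilyloxy)cyclohexan-1-olate | CC(C)(C)[Si](C)(C)OC/C=C(C)/C#C[C@]1(O[Li])C(C)(C)C[C@H](O[Si](CC)(CC)CC)C[C@@]1(C)O[Si](CC)(CC)CC | intermediate
16 | (1R,2R,4S)-1-[(3E)-5-(tert-butyldimethylsilyloxy)-3-methylpent-3-en-1-yn-1-yl]-2,6,6-trimethyl-2,4-bis(triethylsilyloxy)cyclohexyl methyl carbonate | CC(C)(C)[Si](C)(C)OC/C=C(C)/C#C[C@]1(OC(=O)OC)C(C)(C)C[C@H](O[Si](CC)(CC)CC)C[C@@]1(C)O[Si](CC)(CC)CC | intermediate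
17 | tert-butyl{[(2E)-3-methyl-5-[(2R,4S)-2,6,6-trimethyl-2,4-bis(triethylsilyloxy)cyclohexylidene]penta-2,4-dien-1-yl]oxy}dimethylsilane, allene axis S (carotenoid 6S: the C9 substituent on C8 lies on the ring face of the C5 oxygen) | CC(C)(C)[Si](C)(C)OC\C=C(/C)C([H])=[C@]=C1C(C)(C)C[C@H](O[Si](CC)(CC)CC)C[C@@]1(C)O[Si](CC)(CC)CC | intermediate
18 | (1S,3R)-4-[(3E)-5-hydroxy-3-methylpenta-1,3-dien-1-ylidene]-3,5,5-trimethylcyclohexane-1,3-diol, allene axis S (carotenoid 3S,5R,6S) | OC\C=C(/C)C([H])=[C@]=C1C(C)(C)C[C@H](O)C[C@@]1(C)O | intermediate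
19 | (2R,6S,7aR)-2-[(2E)-4-hydroxybut-2-en-2-yl]-4,4,7a-trimethyl-2,4,5,6,7,7a-hexahydro-1-benzofuran-6-ol | OC\C=C(/C)[C@H]1C=C2C(C)(C)C[C@H](O)C[C@@]2(C)O1 | intermediate
20 | (2E)-3-[(2R,6S,7aR)-6-hydroxy-4,4,7a-trimethyl-2,4,5,6,7,7a-hexahydro-1-benzofuran-2-yl]but-2-enal | O=C\C=C(/C)[C@H]1C=C2C(C)(C)C[C@H](O)C[C@@]2(C)O1 | intermediate
21 | (2E,4E,6E)-2,7-dimethylocta-2,4,6-trienedial | O=C/C(C)=C/C=C/C=C(C)/C=O | starting material
22 | (2E,4E,6E)-2,7-dimethylocta-2,4,6-triene-1,8-diol | OC/C(C)=C/C=C/C=C(C)/CO | intermediate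
23 | (2E,4E,6E)-1,8-dibromo-2,7-dimethylocta-2,4,6-triene | BrC/C(C)=C/C=C/C=C(C)/CBr | intermediate
24 | tetraethyl [(2E,4E,6E)-2,7-dimethylocta-2,4,6-triene-1,8-diyl]bis(phosphonate) | CCOP(=O)(OCC)C/C(C)=C/C=C/C=C(C)/CP(=O)(OCC)OCC | intermediate
25 | monosodium salt of 24 (phosphonate carbanion) | [Na+].CCOP(=O)(OCC)[CH-]/C(C)=C/C=C/C=C(C)/CP(=O)(OCC)OCC | intermediate
26 | diethyl [(2E,4E,6E,8E,10E)-11-[(2R,6S,7aR)-6-hydroxy-4,4,7a-trimethyl-2,4,5,6,7,7a-hexahydro-1-benzofuran-2-yl]-2,7-dimethyldodeca-2,4,6,8,10-pentaen-1-yl]phosphonate | CCOP(=O)(OCC)C/C(C)=C/C=C/C=C(C)/C=C/C=C(\C)[C@H]1C=C2C(C)(C)C[C@H](O)C[C@@]2(C)O1 | intermediate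
27 | disodium salt of 26 (alkoxide and phosphonate carbanion) | [Na+].[Na+].CCOP(=O)(OCC)[CH-]/C(C)=C/C=C/C=C(C)/C=C/C=C(\C)[C@H]1C=C2C(C)(C)C[C@H]([O-])C[C@@]2(C)O1 | intermediate
28 | (3S,5R,6S,3′S,5′R,8′R)-5′,8′-epoxy-3,5-bis(triethylsilyloxy)-5,6,5′,8′-tetrahydro-β,β-carotene-6,3′-diol (all-E) | CC(/C=C/C=C(C)/C=C/[C@]1(O)C(C)(C)C[C@H](O[Si](CC)(CC)CC)C[C@@]1(C)O[Si](CC)(CC)CC)=C\C=C\C=C(C)\C=C\C=C(/C)[C@H]1C=C2C(C)(C)C[C@H](O)C[C@@]2(C)O1 | intermediate
29 | (3S,5R,6S,3′S,5′R,8′R)-5′,8′-epoxy-5,6,5′,8′-tetrahydro-β,β-carotene-3,5,6,3′-tetrol (all-E) | CC(/C=C/C=C(C)/C=C/[C@]1(O)C(C)(C)C[C@H](O)C[C@@]1(C)O)=C\C=C\C=C(C)\C=C\C=C(/C)[C@H]1C=C2C(C)(C)C[C@H](O)C[C@@]2(C)O1 | target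

**Summary**

Total step count: 18. Longest linear sequence: 11 steps (steps 1, 2, 3, 8, 9, 10, 11, 12, 16, 17, 18).

**Steps most likely to fail**

Step 2 (Proposed new method). What may go wrong: the enamine may fail to discriminate between the two aldehydes; the first aldol may dehydrate or be followed by an intramolecular aldol from C4 onto the C6 aldehyde; the carbene may add too slowly to the neopentyl aldehyde held as a lactol; or the ring closure may show poor facial selectivity at the ketone, giving the C5 epimer. The fallback uses known chemistry and does not draw on compounds 1 to 6. It sets out from purchased (4R,6R)-4-hydroxy-2,2,6-trimethylcyclohexan-1-one F1 and comes back to the route at compound 7. The hydroxyl is silylated (Et3SiCl, imidazole) to (4R,6R)-2,2,6-trimethyl-4-(triethylsilyloxy)cyclohexan-1-one F2. Enolisation toward the only α-CH (LiN(i-Pr)2, Me3SiCl, THF, −78 °C) gives triethyl{[(1R)-3,5,5-trimethyl-4-(trimethylsilyloxy)cyclohex-3-en-1-yl]oxy}silane F3. Rubottom oxidation (3-chloroperbenzoic acid, NaHCO3, CH2Cl2, then mild removal of the transposed trimethylsilyl group) is expected to occur mainly from the face anti to the C3 silyloxy group, giving (2R,4S)-2-hydroxy-2,6,6-trimethyl-4-(triethylsilyloxy)cyclohexan-1-one F4; the minor epimer is to be removed by chromatography. Et3SiOTf and 2,6-lutidine then give 7.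

Step 9. What may go wrong: hydride may be delivered to C6 instead of C8, giving the alkyne; the allenylpalladium intermediate may equilibrate before hydride transfer, eroding the centre-to-axis transfer; or the hindered tertiary carbonate may ionise slowly. The fallback sets out from compound 11 and comes back at compound 19, giving up control at C8′. Bu4NF frees (1S,2R,4S)-1-[(1E,3E)-5-hydroxy-3-methylpenta-1,3-dien-1-yl]-2,6,6-trimethylcyclohexane-1,2,4-triol F5. A trace of acid (pyridinium p-toluenesulfonate, CH2Cl2, 0 °C) then ionises the tertiary allylic C6 hydroxyl and the C5 hydroxyl captures the cation at C8, which is the acid-induced furanoid rearrangement known for 5,6-epoxy and 5,6-dihydroxy end groups. This should give 19 together with its C8 epimer (2S,6S,7aR)-2-[(2E)-4-hydroxybut-2-en-2-yl]-4,4,7a-trimethyl-2,4,5,6,7,7a-hexahydro-1-benzofuran-6-ol F6, to be separated by chromatography.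

Step 11. What may go wrong: the gold-activated vinylallene may undergo a competing carbocyclisation, or the product may epimerise at C8′ through Lewis-acid ionisation of the doubly allylic ether. The fallback sets out from compound 18 and comes back at compound 19. N-Iodosuccinimide (CH2Cl2, −20 °C) triggers the same 5-endo closure through an iodonium ion, with the same axis-to-centre transfer, to give (2S,6S,7aR)-2-[(2E)-4-hydroxybut-2-en-2-yl]-3-iodo-4,4,7a-trimethyl-2,4,5,6,7,7a-hexahydro-1-benzofuran-6-ol F7. Radical reduction (Bu3SnH, azobisisobutyronitrile, toluene, 80 °C) then removes the iodine to give 19.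

Further compounds
F1 | step 2 | (4R,6R)-4-hydroxy-2,2,6-trimethylcyclohexan-1-one (purchased) | O=C1C(C)(C)C[C@H](O)C[C@H]1C
F2 | step 2 | (4R,6R)-2,2,6-trimethyl-4-(triethylsilyloxy)cyclohexan-1-one | O=C1C(C)(C)C[C@H](O[Si](CC)(CC)CC)C[C@H]1C
F3 | step 2 | triethyl{[(1R)-3,5,5-trimethyl-4-(trimethylsilyloxy)cyclohex-3-en-1-yl]oxy}silane | C[Si](C)(C)OC1=C(C)C[C@@H](O[Si](CC)(CC)CC)CC1(C)C
F4 | step 2 | (2R,4S)-2-hydroxy-2,6,6-trimethyl-4-(triethylsilyloxy)cyclohexan-1-one | O=C1C(C)(C)C[C@H](O[Si](CC)(CC)CC)C[C@@]1(C)O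
F5 | step 9 | (1S,2R,4S)-1-[(1E,3E)-5-hydroxy-3-methylpenta-1,3-dien-1-yl]-2,6,6-trimethylcyclohexane-1,2,4-triol | OC/C=C(C)/C=C/[C@]1(O)C(C)(C)C[C@H](O)C[C@@]1(C)O
F6 | step 9 | (2S,6S,7aR)-2-[(2E)-4-hydroxybut-2-en-2-yl]-4,4,7a-trimethyl-2,4,5,6,7,7a-hexahydro-1-benzofuran-6-ol | OC\C=C(/C)[C@@H]1C=C2C(C)(C)C[C@H](O)C[C@@]2(C)O1
F7 | step 11 | (2S,6S,7aR)-2-[(2E)-4-hydroxybut-2-en-2-yl]-3-iodo-4,4,7a-trimethyl-2,4,5,6,7,7a-hexahydro-1-benzofuran-6-ol | OC\C=C(/C)[C@H]1C(I)=C2C(C)(C)C[C@H](O)C[C@@]2(C)O1
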